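**Strategy.** Ring C of the upper flavan is closed by forming C2–C3. DDQ turns an open 3,4-bis(benzyloxy)benzyl aryl ether into an O-aryl oxocarbenium ion at C2; C3 of a (Z)-enol acetate on ring A attacks it because C4 is benzylic to the phloroglucinol ring A, and the C3 acetate captures the C4 cation. One operation gives the all-cis 3-acetoxy-4-hydroxyflavan with three stereocentres. After resolution, the (2R,3R,4R) enantiomer is the C4 electrophile for C8 of protected epicatechin, and its mirror image is the terminal 3,4-cis-diol unit, attached by oxidative etherification at the lower C4. Deacetylation and hydrogenolysis finish the route.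

Key step: step 5

Remark: the target is read as epicatechin-(4β→8)-epicatechin whose lower C4 carries, β and through an ether oxygen, C4 of the (2S,3S,4S) all-cis flavan-3,4-diol; racemic compounds are written as the two enantiomers joined by a dot, and 1, 3 and 12 are taken as purchasable.

**Route**

Step 1
Reactants: 1 3,5-bis(benzyloxy)phenol
Product: 2 4,6-bis(benzyloxy)-2-hydroxybenzaldehyde
Conditions: MgCl2, Et3N, (CH2O)n, MeCN, reflux
Reagents that add atoms: paraformaldehyde (as formaldehyde), C=O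
Why: Casnati–Skattebøl ortho-formylation: magnesium-phenoxide chelation directs formaldehyde to one of the two equivalent positions ortho to the hydroxyl, and excess formaldehyde serves as hydride acceptor to reach the aldehyde level.

Step 2
Reactants: 2 4,6-bis(benzyloxy)-2-hydroxybenzaldehyde; 3 3,4-bis(benzyloxy)benzyl chloride
Product: 4 2,4-bis(benzyloxy)-6-{[3,4-bis(benzyloxy)phenyl]methoxy}benzaldehyde
Conditions: K2CO3, NaI (cat.), DMF, 60 °C
Reagents that add atoms: none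
Why: Williamson etherification of the hydrogen-bonded phenol with the activated benzylic chloride installs the future C2 and ring B as a plain benzyl ether.

Step 3
Reactants: 4 2,4-bis(benzyloxy)-6-{[3,4-bis(benzyloxy)phenyl]methoxy}benzaldehyde
Product: 5 1,5-bis(benzyloxy)-3-{[3,4-bis(benzyloxy)phenyl]methoxy}-2-ethynylbenzene
Conditions: dimethyl (1-diazo-2-oxopropyl)phosphonate, K2CO3, MeOH/THF, rt
Reagents that add atoms: dimethyl (1-diazo-2-oxopropyl)phosphonate, COP(=O)(OC)C(=[N+]=[N-])C(C)=O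
Why: Seyferth–Gilbert homologation with the Ohira–Bestmann reagent under mild base should convert the hindered aryl aldehyde into the terminal alkyne without touching the ethers.

Step 4
Reactants: 5 1,5-bis(benzyloxy)-3-{[3,4-bis(benzyloxy)phenyl]methoxy}-2-ethynylbenzene
Product: 6 (Z)-2-[2,4-bis(benzyloxy)-6-{[3,4-bis(benzyloxy)phenyl]methoxy}phenyl]ethenyl acetate
Conditions: Ru(2-methylallyl)2(dppb) (2 mol %), AcOH, toluene, 60 °C
Reagents that add atoms: acetic acid, CC(=O)O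
Why: Ruthenium-catalysed anti-Markovnikov addition of a carboxylic acid to a terminal alkyne through a vinylidene intermediate at the metal should give the (Z)-enol ester, which fixes the alkene geometry that later becomes the axial C3–O bond.

Step 5
Reactants: 6 (Z)-2-[2,4-bis(benzyloxy)-6-{[3,4-bis(benzyloxy)phenyl]methoxy}phenyl]ethenyl acetate
Product: 9 rac-(2R*,3R*,4R*)-5,7-bis(benzyloxy)-2-[3,4-bis(benzyloxy)phenyl]-4-hydroxychroman-3-yl acetate (2,3-cis-3,4-cis), via oxocarbenium ion 7 (not isolated), via acetoxonium ion 8 (not isolated)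
Conditions: DDQ (1.1 equiv), 2,6-dichloropyridine, 4 Å MS, ClCH2CH2Cl, 0 °C to rt; then THF/H2O, NaHCO3, rt
Reagents that add atoms: water, O
Why: Proposed new method: DDQ should abstract hydride from the only benzylic ether CH2 activated by a dialkoxyphenyl ring (C2), giving the (E)-O-aryl oxocarbenium ion 7, which attacks C3 of the (Z)-enol acetate in a 6-endo-trig Prins closure that forms C2–C3, because the charge developing at C4 is carried by the 5,7-dioxygenated ring A while the acetoxy group is only a weak donor, so that attack at C4 (five-membered ring) should lose. The closest known reaction types are the DDQ-mediated oxidative Prins-type cyclisation of benzylic ethers onto enol acetates and the Prins cyclisation of styrenes; new are the O-aryl oxocarbenium ion and the oxygen-bearing alkene terminus. In the chair-like transition state the C2 aryl group is equatorial (from the E-oxocarbenium geometry) and the acetoxy group of the Z-alkene becomes axial, which sets 2,3-cis. The C4 cation is closed by the acetate carbonyl oxygen in a 5-exo-trig capture to the cis-fused 1,3-dioxolan-2-ylium ion 8, so the new C4–O bond must lie on the face of C3–O, and water then adds at the acylium carbon (Woodward-type hydrolysis), the orthoacid collapsing to the axial 3-acetate and the free 4-hydroxyl (3,4-cis). The step needs chemoselective hydride abstraction (the PhCH2O groups are much slower), exclusion of water until the cyclisation is over, and attack at C3 rather than C4; the product is racemic because 6 is achiral, and both enantiomers are used.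

Step 6
Reactants: 9 rac-(2R*,3R*,4R*)-5,7-bis(benzyloxy)-2-[3,4-bis(benzyloxy)phenyl]-4-hydroxychroman-3-yl acetate
Product: 10 (2R,3R,4R)-5,7-bis(benzyloxy)-2-[3,4-bis(benzyloxy)phenyl]-4-hydroxychroman-3-yl acetate; 11 the (2S,3S,4S) enantiomer of 10, collected from the same separation
Conditions: preparative chiral SFC, amylose tris(3,5-dimethylphenylcarbamate) phase, CO2/2-propanol
Reagents that add atoms: none
Why: Chromatographic resolution on a chiral stationary phase separates the enantiomers without any bond change; 10 serves the upper unit and 11, the other fraction of the same separation, serves the terminal unit in step 10, and the assignment would be secured by correlating 10 with material made from 13.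

Step 7
Reactants: 12 (−)-epicatechin
Product: 13 5,7,3',4'-tetra-O-benzyl-(−)-epicatechin
Conditions: BnBr, K2CO3, DMF, 0 °C to rt
Reagents that add atoms: benzyl bromide, BrCc1ccccc1
Why: Phenol O-benzylation under carbonate base should leave the secondary 3-hydroxyl free and C2 unepimerised.

Step 8
Reactants: 13 5,7,3',4'-tetra-O-benzyl-(−)-epicatechin
Product: 14 3,5,7,3',4'-penta-O-benzyl-(−)-epicatechin
Conditions: NaH, BnBr, Bu4NI (cat.), DMF, 0 °C to rt
Reagents that add atoms: benzyl bromide, BrCc1ccccc1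
Why: Williamson benzylation caps the remaining secondary alcohol so that it cannot compete as a nucleophile in step 10.

Step 9
Reactants: 10 (2R,3R,4R)-5,7-bis(benzyloxy)-2-[3,4-bis(benzyloxy)phenyl]-4-hydroxychroman-3-yl acetate; 14 3,5,7,3',4'-penta-O-benzyl-(−)-epicatechin
Product: 15 3-O-acetyl-5,7,3',4'-tetra-O-benzyl-epicatechin-(4β→8)-3,5,7,3',4'-penta-O-benzyl-epicatechin (upper unit 2R,3R,4R; lower unit 2R,3R)
Conditions: TMSOTf (0.2 equiv), 4 Å MS, CH2Cl2, −78 to −30 °C; 14 in excess (3 equiv)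
Reagents that add atoms: none
Why: Lewis-acid-mediated Friedel–Crafts coupling of a flavan-4-ol with a flavan-3-ol nucleophile: TMSOTf ionises the benzylic C4–OH of 10, the axial 3-acetoxy group blocks the α face (anchimeric assistance), and C8 of 14, in excess to suppress oligomerisation, should add from the β face to set the upper C4 as 4β (3,4-trans).

Step 10
Reactants: 15 the 4β→8 dimer; 11 (2S,3S,4S)-5,7-bis(benzyloxy)-2-[3,4-bis(benzyloxy)phenyl]-4-hydroxychroman-3-yl acetate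
Product: 17 protected trimer in which the lower C4 of 15 carries, 4β, the C4 oxygen of 11 as an ether (lower unit 2R,3R,4S; terminal unit 2S,3S,4S), via benzylic cation 16 (not isolated)
Conditions: DDQ (1.05 equiv), 4 Å MS, CH2Cl2, 0 °C to rt; then 11 (2 equiv), rt
Reagents that add atoms: none
Why: DDQ-mediated benzylic oxidation and alkoxylation at C4 of a benzylated flavan-3-ol: hydride is taken from the only CH2 next to an electron-rich ring, and 11, added after DDQ is consumed so that its own carbinol C–H is spared, should enter anti to the axial 3-benzyloxy group (4β, 3,4-trans), while C4 of 11 keeps its configuration because only its O–H bond reacts.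

Step 11
Reactants: 17 protected trimer bis-acetate
Product: 18 trideca-O-benzyl trimer with free upper and terminal 3-hydroxyls
Conditions: K2CO3 (cat.), MeOH/THF, rt
Reagents that add atoms: none
Why: Base-catalysed methanolysis removes both secondary acetates; without free phenols the benzylic ether bridge cannot eliminate.

Step 12
Reactants: 18 trideca-O-benzyl trimer
Product: 19 CNP0310719.1
Conditions: H2 (1 atm), Pd(OH)2/C, THF/MeOH/H2O, rt
Reagents that add atoms: none
Why: Hydrogenolysis cleaves the thirteen O-benzyl groups, whereas the hindered secondary benzylic C–O bonds (C2–O1 of each ring C and the C4–O–C4 bridge) should react far more slowly, so the reaction is stopped at the calculated hydrogen uptake.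

**Compound list**

1 | 3,5-bis(benzyloxy)phenol | Oc1cc(OCc2ccccc2)cc(OCc2ccccc2)c1 | starting material
2 | 4,6-bis(benzyloxy)-2-hydroxybenzaldehyde | O=Cc1c(O)cc(OCc2ccccc2)cc1OCc1ccccc1 | intermediate
3 | 3,4-bis(benzyloxy)benzyl chloride | ClCc1ccc(OCc2ccccc2)c(OCc2ccccc2)c1 | starting material
4 | 2,4-bis(benzyloxy)-6-{[3,4-bis(benzyloxy)phenyl]methoxy}benzaldehyde | O=Cc1c(OCc2ccc(OCc3ccccc3)c(OCc3ccccc3)c2)cc(OCc2ccccc2)cc1OCc1ccccc1 | intermediate
5 | 1,5-bis(benzyloxy)-3-{[3,4-bis(benzyloxy)phenyl]methoxy}-2-ethynylbenzene | C#Cc1c(OCc2ccc(OCc3ccccc3)c(OCc3ccccc3)c2)cc(OCc2ccccc2)cc1OCc1ccccc1 | intermediate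
6 | (Z)-2-[2,4-bis(benzyloxy)-6-{[3,4-bis(benzyloxy)phenyl]methoxy}phenyl]ethenyl acetate | CC(=O)O/C=C\c1c(OCc2ccc(OCc3ccccc3)c(OCc3ccccc3)c2)cc(OCc2ccccc2)cc1OCc1ccccc1 | intermediate
7 | O-aryl oxocarbenium ion from 6 (cation, DDQH− as counter-ion) | CC(=O)O/C=C\c1c([O+]=Cc2ccc(OCc3ccccc3)c(OCc3ccccc3)c2)cc(OCc2ccccc2)cc1OCc1ccccc1 | intermediate
8 | rac-2,3-cis flavan with a cis-fused 2-methyl-1,3-dioxolan-2-ylium ring across C3–C4 (cation) | C(c1ccccc1)Oc1cc(OCc2ccccc2)c2c(c1)O[C@H](c1ccc(OCc3ccccc3)c(OCc3ccccc3)c1)[C@@H]3OC(C)=[O+][C@H]23.C(c1ccccc1)Oc1cc(OCc2ccccc2)c2c(c1)O[C@@H](c1ccc(OCc3ccccc3)c(OCc3ccccc3)c1)[C@H]3OC(C)=[O+][C@@H]23 | intermediate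
9 | rac-(2R*,3R*,4R*)-5,7-bis(benzyloxy)-2-[3,4-bis(benzyloxy)phenyl]-4-hydroxychroman-3-yl acetate | C(c1ccccc1)Oc1cc(OCc2ccccc2)c2c(c1)O[C@H](c1ccc(OCc3ccccc3)c(OCc3ccccc3)c1)[C@H](OC(C)=O)[C@@H]2O.C(c1ccccc1)Oc1cc(OCc2ccccc2)c2c(c1)O[C@@H](c1ccc(OCc3ccccc3)c(OCc3ccccc3)c1)[C@@H](OC(C)=O)[C@H]2O | intermediate
10 | (2R,3R,4R)-5,7-bis(benzyloxy)-2-[3,4-bis(benzyloxy)phenyl]-4-hydroxychroman-3-yl acetate | C(c1ccccc1)Oc1cc(OCc2ccccc2)c2c(c1)O[C@H](c1ccc(OCc3ccccc3)c(OCc3ccccc3)c1)[C@H](OC(C)=O)[C@@H]2O | intermediate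
11 | (2S,3S,4S)-5,7-bis(benzyloxy)-2-[3,4-bis(benzyloxy)phenyl]-4-hydroxychroman-3-yl acetate (the other fraction of the step 6 separation) | C(c1ccccc1)Oc1cc(OCc2ccccc2)c2c(c1)O[C@@H](c1ccc(OCc3ccccc3)c(OCc3ccccc3)c1)[C@@H](OC(C)=O)[C@H]2O | intermediate
12 | (−)-epicatechin, (2R,3R) | Oc1cc(O)c2c(c1)O[C@H](c1ccc(O)c(O)c1)[C@H](O)C2 | starting material
13 | 5,7,3',4'-tetra-O-benzyl-(−)-epicatechin | C(c1ccccc1)Oc1cc(OCc2ccccc2)c2c(c1)O[C@H](c1ccc(OCc3ccccc3)c(OCc3ccccc3)c1)[C@H](O)C2 | intermediate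
14 | 3,5,7,3',4'-penta-O-benzyl-(−)-epicatechin | C(c1ccccc1)Oc1cc(OCc2ccccc2)c2c(c1)O[C@H](c1ccc(OCc3ccccc3)c(OCc3ccccc3)c1)[C@H](OCc1ccccc1)C2 | intermediate
15 | 3-O-acetyl-5,7,3',4'-tetra-O-benzyl-epicatechin-(4β→8)-penta-O-benzyl-epicatechin | C(c1ccccc1)Oc1cc(OCc2ccccc2)c2c(c1)O[C@H](c1ccc(OCc3ccccc3)c(OCc3ccccc3)c1)[C@H](OC(C)=O)[C@H]2c1c(OCc3ccccc3)cc(OCc3ccccc3)c3c1O[C@H](c1ccc(OCc4ccccc4)c(OCc4ccccc4)c1)[C@H](OCc1ccccc1)C3 | intermediate
16 | C4 benzylic cation of the lower unit of 15 (DDQH− as counter-ion) | C(c1ccccc1)Oc1cc(OCc2ccccc2)c2c(c1)O[C@H](c1ccc(OCc3ccccc3)c(OCc3ccccc3)c1)[C@H](OC(C)=O)[C@H]2c1c(OCc3ccccc3)cc(OCc3ccccc3)c3c1O[C@H](c1ccc(OCc4ccccc4)c(OCc4ccccc4)c1)[C@H](OCc1ccccc1)[CH+]3 | intermediate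
17 | protected trimer, upper and terminal 3-O-acetates, lower C4 (4β)–O–C4 terminal ether | C(c1ccccc1)Oc1cc(OCc2ccccc2)c2c(c1)O[C@H](c1ccc(OCc3ccccc3)c(OCc3ccccc3)c1)[C@H](OC(C)=O)[C@H]2c1c(OCc3ccccc3)cc(OCc3ccccc3)c3c1O[C@H](c1ccc(OCc4ccccc4)c(OCc4ccccc4)c1)[C@H](OCc1ccccc1)[C@H]3O[C@H]1c2c(OCc4ccccc4)cc(OCc4ccccc4)cc2O[C@@H](c2ccc(OCc4ccccc4)c(OCc4ccccc4)c2)[C@H]1OC(C)=O | intermediate
18 | trideca-O-benzyl trimer with free upper and terminal 3-hydroxyls | C(c1ccccc1)Oc1cc(OCc2ccccc2)c2c(c1)O[C@H](c1ccc(OCc3ccccc3)c(OCc3ccccc3)c1)[C@H](O)[C@H]2c1c(OCc3ccccc3)cc(OCc3ccccc3)c3c1O[C@H](c1ccc(OCc4ccccc4)c(OCc4ccccc4)c1)[C@H](OCc1ccccc1)[C@H]3O[C@H]1c2c(OCc4ccccc4)cc(OCc4ccccc4)cc2O[C@@H](c2ccc(OCc4ccccc4)c(OCc4ccccc4)c2)[C@H]1O | intermediate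
19 | CNP0310719.1 (upper unit 2R,3R,4R; lower unit 2R,3R,4S; terminal unit 2S,3S,4S) | Oc1cc(O)c2c(c1)O[C@H](c1ccc(O)c(O)c1)[C@H](O)[C@H]2c1c(O)cc(O)c2c1O[C@H](c1ccc(O)c(O)c1)[C@H](O)[C@H]2O[C@H]1c2c(O)cc(O)cc2O[C@@H](c2ccc(O)c(O)c2)[C@H]1O | target

**Step count and risks**

Total step count: 12. Longest linear sequence: 10 steps (steps 1–6 and 9–12).

Steps most likely to fail:

1. Step 5 (Proposed new method). What may go wrong: closure through C4 of the alkene to a dihydrobenzofuran instead of through C3; hydrolytic loss of the oxidised benzyl ether before cyclisation; oxidation of the electron-rich styrene by DDQ; or capture of the C4 cation by water from the β face (3,4-trans). The fallback uses known reactions only and still makes the C2–C3 bond in the ring closure, now as an enol-ether double bond; it sets out from 1 and comes back at 9. O-Allylation of 1 (allyl bromide, K2CO3, acetone) would give 1-(allyloxy)-3,5-bis(benzyloxy)benzene F1, and aromatic Claisen rearrangement (N,N-diethylaniline, 190 °C) would give 2-allyl-3,5-bis(benzyloxy)phenol F2. Acylation with 3,4-bis(benzyloxy)benzoyl chloride (Et3N, DMAP, CH2Cl2) would give 2-allyl-3,5-bis(benzyloxy)phenyl 3,4-bis(benzyloxy)benzoate F3. Methylenation of the ester carbonyl with the Tebbe reagent Cp2Ti(μ-CH2)(μ-Cl)AlMe2 would give the aryl 1-arylvinyl ether F4. Ring-closing olefin metathesis with the second-generation Grubbs catalyst RuCl2(=CHPh)(H2IMes)(PCy3) in toluene at 70 °C would close ring C at C2=C3 to 5,7-bis(benzyloxy)-2-[3,4-bis(benzyloxy)phenyl]-4H-chromene F5. Epoxidation with dimethyldioxirane at −78 °C would give the racemic 2,3-epoxyflavan F6; LiBHEt3 added to the same flask should open it at the acetal carbon C2 anti to the epoxide oxygen, giving racemic 2,3-cis 5,7,3',4'-tetra-O-benzylflavan-3-ol F7. Acetylation (Ac2O, pyridine) would give the racemic 3-acetate F8; DDQ in CH2Cl2/H2O would give the racemic 4β-hydroxy 3-acetate (3,4-trans) F9; Dess–Martin periodinane would give the racemic 3-acetoxyflavan-4-one F10. NaBH4 (THF/MeOH, −40 °C), with hydride entering anti to the axial 3-acetoxy group, should give the all-cis alcohol 9.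

2. Step 10. What may go wrong: oxidation of the carbinol C–H of 11 or of the upper C4–H by residual DDQ, ionisation of the C4–OH of 11 under the weakly acidic conditions, and slow capture of the hindered lower C4 cation by the hindered secondary alcohol, so that self-condensation of the cation wins. The fallback separates oxidation from ether formation and activates sulfur instead of relying on the DDQ ion pair; it sets out from 15 and comes back at 17. DDQ oxidation of 15 in CH2Cl2 with excess 2-ethoxyethanol would give the lower-unit 4β-(2-ethoxyethoxy) dimer F11. Exchange with 2-mercaptobenzothiazole (BF3·OEt2, CH2Cl2, −40 °C; no acid-labile ether bridge is present yet) would give the lower-unit 4β-(1,3-benzothiazol-2-ylsulfanyl) dimer F12. Thiophilic activation with AgBF4 in the presence of 2,6-di-tert-butyl-4-methylpyridine and 11 (THF/CH2Cl2, −40 °C) should deliver the ether 17 under non-acidic conditions.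

3. Step 4. What may go wrong: Markovnikov addition of the acid, or loss of Z selectivity, on the electron-rich, di-ortho-substituted arylalkyne. The fallback fixes the Z geometry at boron first; it sets out from 5 and comes back at 6. Rhodium-catalysed trans-hydroboration ([RhCl(cod)]2, P(iPr)3, Et3N, pinacolborane, cyclohexane) would give the (Z)-alkenyl pinacol boronate F13. KHF2 in MeOH/H2O would give the potassium (Z)-alkenyltrifluoroborate F14. Chan–Lam coupling with acetic acid (Cu(OAc)2, 4 Å MS, O2, CH2Cl2) should form the C–O bond with retention of geometry and give 6.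

Further compounds
F1 | step 5 | 1-(allyloxy)-3,5-bis(benzyloxy)benzene | C=CCOc1cc(OCc2ccccc2)cc(OCc2ccccc2)c1
F2 | step 5 | 2-allyl-3,5-bis(benzyloxy)phenol | C=CCc1c(O)cc(OCc2ccccc2)cc1OCc1ccccc1
F3 | step 5 | 2-allyl-3,5-bis(benzyloxy)phenyl 3,4-bis(benzyloxy)benzoate | C=CCc1c(OC(=O)c2ccc(OCc3ccccc3)c(OCc3ccccc3)c2)cc(OCc2ccccc2)cc1OCc1ccccc1
F4 | step 5 | 2-allyl-3,5-bis(benzyloxy)phenyl 1-[3,4-bis(benzyloxy)phenyl]vinyl ether | C=CCc1c(OC(=C)c2ccc(OCc3ccccc3)c(OCc3ccccc3)c2)cc(OCc2ccccc2)cc1OCc1ccccc1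
F5 | step 5 | 5,7-bis(benzyloxy)-2-[3,4-bis(benzyloxy)phenyl]-4H-chromene | C(c1ccccc1)Oc1cc(OCc2ccccc2)c2c(c1)OC(c1ccc(OCc3ccccc3)c(OCc3ccccc3)c1)=CC2
F6 | step 5 | rac-5,7-bis(benzyloxy)-2-[3,4-bis(benzyloxy)phenyl]-2,3-epoxychroman | C(c1ccccc1)Oc1cc(OCc2ccccc2)c2c(c1)O[C@]3(c1ccc(OCc4ccccc4)c(OCc4ccccc4)c1)O[C@@H]3C2.C(c1ccccc1)Oc1cc(OCc2ccccc2)c2c(c1)O[C@@]3(c1ccc(OCc4ccccc4)c(OCc4ccccc4)c1)O[C@H]3C2
F7 | step 5 | rac-2,3-cis-5,7,3',4'-tetra-O-benzylflavan-3-ol | C(c1ccccc1)Oc1cc(OCc2ccccc2)c2c(c1)O[C@H](c1ccc(OCc3ccccc3)c(OCc3ccccc3)c1)[C@H](O)C2.C(c1ccccc1)Oc1cc(OCc2ccccc2)c2c(c1)O[C@@H](c1ccc(OCc3ccccc3)c(OCc3ccccc3)c1)[C@@H](O)C2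
F8 | step 5 | rac-2,3-cis-5,7,3',4'-tetra-O-benzylflavan-3-yl acetate | C(c1ccccc1)Oc1cc(OCc2ccccc2)c2c(c1)O[C@H](c1ccc(OCc3ccccc3)c(OCc3ccccc3)c1)[C@H](OC(C)=O)C2.C(c1ccccc1)Oc1cc(OCc2ccccc2)c2c(c1)O[C@@H](c1ccc(OCc3ccccc3)c(OCc3ccccc3)c1)[C@@H](OC(C)=O)C2
F9 | step 5 | rac-2,3-cis-3,4-trans-4-hydroxy-5,7,3',4'-tetra-O-benzylflavan-3-yl acetate | C(c1ccccc1)Oc1cc(OCc2ccccc2)c2c(c1)O[C@H](c1ccc(OCc3ccccc3)c(OCc3ccccc3)c1)[C@H](OC(C)=O)[C@H]2O.C(c1ccccc1)Oc1cc(OCc2ccccc2)c2c(c1)O[C@@H](c1ccc(OCc3ccccc3)c(OCc3ccccc3)c1)[C@@H](OC(C)=O)[C@@H]2O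
F10 | step 5 | rac-2,3-cis-4-oxo-5,7,3',4'-tetra-O-benzylflavan-3-yl acetate | C(c1ccccc1)Oc1cc(OCc2ccccc2)c2c(c1)O[C@H](c1ccc(OCc3ccccc3)c(OCc3ccccc3)c1)[C@H](OC(C)=O)C2=O.C(c1ccccc1)Oc1cc(OCc2ccccc2)c2c(c1)O[C@@H](c1ccc(OCc3ccccc3)c(OCc3ccccc3)c1)[C@@H](OC(C)=O)C2=O
F11 | step 10 | dimer 15 bearing a 4β-(2-ethoxyethoxy) group at the lower C4 | C(c1ccccc1)Oc1cc(OCc2ccccc2)c2c(c1)O[C@H](c1ccc(OCc3ccccc3)c(OCc3ccccc3)c1)[C@H](OC(C)=O)[C@H]2c1c(OCc3ccccc3)cc(OCc3ccccc3)c3c1O[C@H](c1ccc(OCc4ccccc4)c(OCc4ccccc4)c1)[C@H](OCc1ccccc1)[C@H]3OCCOCC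
F12 | step 10 | dimer 15 bearing a 4β-(1,3-benzothiazol-2-ylsulfanyl) group at the lower C4 | C(c1ccccc1)Oc1cc(OCc2ccccc2)c2c(c1)O[C@H](c1ccc(OCc3ccccc3)c(OCc3ccccc3)c1)[C@H](OC(C)=O)[C@H]2c1c(OCc3ccccc3)cc(OCc3ccccc3)c3c1O[C@H](c1ccc(OCc4ccccc4)c(OCc4ccccc4)c1)[C@H](OCc1ccccc1)[C@H]3Sc1nc2ccccc2s1
F13 | step 4 | (Z)-2-[2,4-bis(benzyloxy)-6-{[3,4-bis(benzyloxy)phenyl]methoxy}phenyl]ethenylboronic acid pinacol ester | CC1(C)OB(/C=C\c2c(OCc3ccc(OCc4ccccc4)c(OCc4ccccc4)c3)cc(OCc3ccccc3)cc2OCc2ccccc2)OC1(C)C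
F14 | step 4 | potassium (Z)-{2-[2,4-bis(benzyloxy)-6-{[3,4-bis(benzyloxy)phenyl]methoxy}phenyl]ethenyl}trifluoroborate | [K+].F[B-](F)(F)/C=C\c1c(OCc2ccc(OCc3ccccc3)c(OCc3ccccc3)c2)cc(OCc2ccccc2)cc1OCc1ccccc1
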